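The readings are calculated on assumed constants; noise was put on by code.

Does the share of target among the products move when the partner charge in the new flasks rises from 0.0120 M to 0.100 M, read at 25 min?

| setting | dusk | spring | midnight | maple | larch | ash | oak |
|---|---|---|---|---|---|---|---|
| substrate | 0.050 M | 0.050 M | 0.050 M | 0.050 M | 0.050 M | 0.050 M | 0.050 M |
| partner | 0.016 M | 0.032 M | 0.083 M | 0.0120 M | 0.0250 M | 0.0500 M | 0.100 M |
| remark | run made earlier | run made earlier | run made earlier |  |  |  |  |
| time |  |  |  | 25 min | 25 min | 25 min | 25 min |

- dusk (time / min: target / %, isomer of the product A / %, isomer of the product B / %): 5.00: 0, 0, 0; 10.0: 1, 6, 0; 15.0: 0, 4, 0; 20.0: 2, 4, 1; 25.0: 2, 6, 0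
- spring (time / min: target / %, isomer of the product A / %, isomer of the product B / %): 5.00: 2, 0, 0; 10.0: 2, 4, 0; 15.0: 3, 9, 3; 20.0: 2, 10, 0; 25.0: 2, 15, 0
- midnight (time / min: target / %, isomer of the product A / %, isomer of the product B / %): 2.00: 0, 0, 0; 4.00: 2, 3, 1; 8.00: 5, 10, 0; 12.0: 5, 14, 0; 25.0: 5, 26, 2

(scatter of a reading: 1.5 percentage points)

1. share of target in all that became target or isomer of the product A or isomer of the product B for maple, larch, ash, oak, in this order
2. the shape of the row from first to last (rises all the way / falls, then rises / falls all the way / hardly changes / rises, then falls)

- steps under discussion: target <-> isomer of the product B; intermediate <-> isomer of the product A; substrate + partner -> intermediate + released group; intermediate <-> target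
- "hardly changes" means that all values lie within two and a half points (for a concentration: within two and a half percent of the largest)

I began with where partner enters. It enters once, in the step that makes intermediate, and target and isomer of the product A form from intermediate by exchanges with no partner in them. If those exchanges stood near balance, partner would set how much material arrived but not how it divided, which is thermodynamic rather than kinetic control of the split. Summing the last readings of dusk, spring and midnight gave 0.191 for the exchange ratio, c(target) over c(isomer of the product A). That made the share 16.1%.

But the target readings are small. Their sum carries a relative scatter of 28.9%, so the level lay somewhere from 12.0% to 19.8%. The flatness, though, rested on the argument and not on that level.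

Isomer of the product B also belongs in the denominator, and counting its readings lowered the share to 15.5%.

A harder objection came from midnight at 8.00 min, which read target 5% where the ratio asked for 1.91%. That is 3.1 percentage points off, against a scatter of 1.5 points, so the balance might lag early on. But the exchanges contain no partner, so I expected such a lag to shift maple and oak together at a common time. I stayed with about 15.5% and a row that hardly changes.

The forecast gave 19%, 16%, 15% and 14%, with the shape falls all the way: “I expect a gentle fall, though "hardly changes" is a close alternative.”

The flasks gave 16.0%, 16.0%, 15.9% and 15.6%: hardly changes. The forecast's row stands within its margin, but its shape does not.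

    target ⇌ isomer of the product B (K = 1.50, k = 0.0180 min⁻¹)
    intermediate ⇌ isomer of the product A (K = 2.60, k = 0.580 min⁻¹)
    substrate + partner → intermediate + released group (k = 0.340 M⁻¹ min⁻¹)
    intermediate ⇌ target (K = 0.460, k = 1.40 min⁻¹)

In oak, the ratio applied to 30.7% of isomer of the product A gives 5.86% of target, and the flask held 5.99%. In maple, with 0.120 of oak's partner charge, it gives 0.907% from 4.75%, and the flask held 0.950%. The main reason for the low height of the share in oak is the backward run from target to intermediate. Taken away in oak, it leaves a share of 76.3% instead of 15.6%.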